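**Retrosynthetic overview**

1. Numbering: chroman O1, C2, C3, C4, C4a, C5 to C8, C8a (ring A = arene, ring B = dihydropyran). The side chain is counted C1', C2', C3' ... outward from C2.
2. Last disconnection: the C5 formyl group, installed by ortho-formylation of the C6 phenol of (R)-δ-tocotrienol.
3. Key disconnection: C2'(sp3)–C3'(sp2). Two C14 halves, an (S)-2-vinylchroman silyl ether and an E-alkenyl iodide, are joined in one flask by hydroboration and B-alkyl Suzuki–Miyaura coupling, and the same basic medium frees the C6 phenol.
4. Enabling feature: C2 of ring B is fully substituted and bears C1'–C2' as an unbranched two-carbon arm, so this arm can be carried as a vinyl group, the only alkene of that half. Boron and later palladium then sit on C2', gamma to O1, so no β-alkoxide loss can occur. C3' is the CH end of the E C3'=C4' alkene whose C4' methyl is cis to C2', which is the retron of a syn methylalumination of a terminal alkyne.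
5. Rings: ring A is bought (2-methylhydroquinone). Ring B is the only ring made, by enantioselective 6-exo Wacker-type closure of the O1–C2 bond, which also sets C2, before the union.

Key step: step 10

Assumption: the (S,S)-configured BOXAX ligand is taken to deliver the 2S vinylchroman, by analogy with closely related 2-alkenylphenols; if the sense of induction proves opposite, the enantiomeric ligand is used.

**Route**

Step 1
Reactants: 1 geranyl bromide; 2 1-(trimethylsilyl)propyne
Product: 4 (E)-(6,10-dimethylundeca-5,9-dien-1-yn-1-yl)trimethylsilane, via lithiated silylpropyne 3 (not isolated)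
Conditions: 2, n-BuLi, THF, −78 to −20 °C; then 1, −78 °C to rt
Reagents that add atoms: none
Why: Propargylic lithiation of the silyl-capped propyne followed by SN2 alkylation with the primary allylic bromide is a standard three-carbon homologation that leaves the E alkene of the geranyl unit untouched.

Step 2
Reactants: 4 (E)-(6,10-dimethylundeca-5,9-dien-1-yn-1-yl)trimethylsilane
Product: 5 (E)-6,10-dimethylundeca-5,9-dien-1-yne
Conditions: K2CO3 (0.2 equiv), MeOH, rt
Reagents that add atoms: none
Why: Carbonate-catalysed methanolysis of the alkynyl carbon–silicon bond (protodesilylation) is fast and touches no other group.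

Step 3
Reactants: 5 (E)-6,10-dimethylundeca-5,9-dien-1-yne
Product: 7 (1E,5E)-1-iodo-2,6,10-trimethylundeca-1,5,9-triene, via alkenylalane 6 (not isolated)
Conditions: Me3Al (2 equiv), Cp2ZrCl2 (0.25 equiv), CH2Cl2, 0 °C to rt; then I2, THF, −30 to 0 °C
Reagents that add atoms: trimethylaluminium, C[Al](C)C; iodine, [I][I]
Why: Negishi zirconium-catalysed carboalumination adds methyl and aluminium syn across the terminal alkyne only, with aluminium on the terminal carbon, and iodinolysis with retention fixes the E geometry of the future C3'=C4' alkene.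

Step 4
Reactants: 8 2-methylhydroquinone
Product: 9 4-[(tert-butyldimethylsilyl)oxy]-2-methylphenol
Conditions: TBSCl (1.0 equiv), imidazole (2 equiv), DMF, 0 °C, N2
Reagents that add atoms: tert-butyldimethylsilyl chloride, CC(C)(C)[Si](C)(C)Cl
Why: Silylation with a bulky chlorosilane should prefer the hydroxyl that has no ortho substituent, which leaves free the hydroxyl that becomes O1.

Step 5
Reactants: 9 4-[(tert-butyldimethylsilyl)oxy]-2-methylphenol
Product: 10 5-[(tert-butyldimethylsilyl)oxy]-2-hydroxy-3-methylbenzaldehyde
Conditions: MgCl2 (anhydrous), Et3N, (CH2O)n, THF, reflux; cold 1 M HCl work-up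
Reagents that add atoms: paraformaldehyde (source of formaldehyde), C=O
Why: Casnati–Skattebøl magnesium-mediated ortho-formylation delivers formaldehyde inside the aryloxymagnesium complex to the only free position ortho to the phenol, the future C4a.

Step 6
Reactants: 10 5-[(tert-butyldimethylsilyl)oxy]-2-hydroxy-3-methylbenzaldehyde
Product: 11 (E)-4-{5-[(tert-butyldimethylsilyl)oxy]-2-hydroxy-3-methylphenyl}but-3-en-2-one
Conditions: Ph3P=CHC(O)CH3, toluene, 80 °C
Reagents that add atoms: 1-(triphenylphosphoranylidene)propan-2-one, CC(=O)C=P(c1ccccc1)(c1ccccc1)c1ccccc1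
Why: Wittig olefination with a stabilised ylide runs under neutral conditions that spare the aryl silyl ether and gives the enone that holds C4, C3, C2 and the C2 methyl group.

Step 7
Reactants: 11 (E)-4-{5-[(tert-butyldimethylsilyl)oxy]-2-hydroxy-3-methylphenyl}but-3-en-2-one
Product: 12 4-{5-[(tert-butyldimethylsilyl)oxy]-2-hydroxy-3-methylphenyl}butan-2-one
Conditions: H2 (1 atm), Pd/C, EtOAc, rt
Reagents that add atoms: none
Why: Catalytic hydrogenation saturates the conjugated alkene far faster than it reduces the ketone or touches the silyl ether.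

Step 8
Reactants: 12 4-{5-[(tert-butyldimethylsilyl)oxy]-2-hydroxy-3-methylphenyl}butan-2-one
Product: 13 4-[(tert-butyldimethylsilyl)oxy]-2-methyl-6-(3-methylpent-3-en-1-yl)phenol (E/Z mixture, used as such)
Conditions: EtPPh3Br (3 equiv), KN(SiMe3)2 (3 equiv), THF, 0 °C to rt
Reagents that add atoms: ethyltriphenylphosphonium bromide, CC[P+](c1ccccc1)(c1ccccc1)c1ccccc1.[Br-]
Why: Wittig ethylidenation with excess ylide (one equivalent is held as the phenoxide) turns the methyl ketone into the trisubstituted alkene whose two new carbons become C1' and C2'.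

Step 9
Reactants: 13 4-[(tert-butyldimethylsilyl)oxy]-2-methyl-6-(3-methylpent-3-en-1-yl)phenol
Product: 14 (S)-tert-butyl[(2,8-dimethyl-2-vinylchroman-6-yl)oxy]dimethylsilane
Conditions: Pd(OCOCF3)2 (10 mol %), (S,S)-Bn-BOXAX [(S)-2,2'-bis((S)-4-benzyl-4,5-dihydrooxazol-2-yl)-1,1'-binaphthyl] (20 mol %), p-benzoquinone (4 equiv), MeOH, rt
Reagents that add atoms: none
Why: In this enantioselective Wacker-type oxidative cyclisation, divalent palladium bound to the axially chiral bis(oxazoline) ligand activates one face of the alkene for 6-exo-trig attack of the phenol oxygen at the more substituted carbon, which sets C2 as S, β-hydride elimination can only run towards the terminal methyl group and so gives the vinyl group, and benzoquinone returns zerovalent palladium to the divalent state.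

Step 10
Reactants: 14 (S)-tert-butyl[(2,8-dimethyl-2-vinylchroman-6-yl)oxy]dimethylsilane; 7 (1E,5E)-1-iodo-2,6,10-trimethylundeca-1,5,9-triene
Product: 17 (R)-δ-tocotrienol, via alkylborane 15 (not isolated), via silyl ether 16 (not isolated)
Conditions: 9-BBN (0.5 M in THF, 1.2 equiv), 0 °C to rt; then degassed H2O, 7 (1.05 equiv), PdCl2(dppf)·CH2Cl2 (5 mol %), AsPh3 (5 mol %), Cs2CO3 (4 equiv), DMF, rt to 40 °C, argon; aq NH4Cl work-up
Reagents that add atoms: 9-borabicyclo[3.3.1]nonane (9-BBN), C1CC2CCCC(C1)B2 (its boron unit is held only in 15; only its hydrogen stays in 17)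
Why: 9-BBN adds to the vinyl group of 14 with boron on the terminal carbon C2' (the fully substituted C2 next door enforces this regiochemistry) to give 15, whose borate, formed with the aqueous base, hands its primary alkyl group to the alkenylpalladium iodide that arises from oxidative addition of zerovalent palladium into the carbon–iodine bond of 7, and reductive elimination makes the C2'–C3' bond. The closest known reaction type is the B-alkyl Suzuki–Miyaura coupling of 9-BBN adducts of terminal alkenes with E-2-methyl-1-iodoalkenes under PdCl2(dppf), AsPh3 and Cs2CO3 in wet DMF. No ring is closed and no stereocentre is made: C2 is remote from every bond change and keeps its configuration, and oxidative addition, transmetalation and reductive elimination all run with retention at C3', so the E geometry of 7 is carried into C3'=C4'. The chemoselectivity needed is secured by the substrate and the order of addition, since 14 holds a single alkene and all B–H is consumed or quenched with water before the triene 7 enters, so the three trisubstituted alkenes never meet a hydroborating agent. β-Hydride loss from the alkylpalladium is held back by the wide-bite-angle dppf ligand, and β-alkoxide loss cannot occur because boron and palladium sit on C2', gamma to O1. The Cs2CO3 in wet DMF that activates boron is also a known medium for cleaving aryl silyl ethers, so 16 should lose its silyl group in the flask, and one operation should deliver the free chromanol 17 with every carbon of the target except the formyl carbon.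

Step 11
Reactants: 17 (R)-δ-tocotrienol
Product: 18 (R)-6-hydroxy-2,8-dimethyl-2-[(3E,7E)-4,8,12-trimethyltrideca-3,7,11-trien-1-yl]chroman-5-carbaldehyde (target)
Conditions: MgCl2 (anhydrous), Et3N, (CH2O)n, MeCN, reflux, argon; cold 1 M HCl work-up
Reagents that add atoms: paraformaldehyde (source of formaldehyde), C=O
Why: In this Casnati–Skattebøl ortho-formylation both positions ortho to the C6 hydroxyl are free, but attack should favour C5, next to the fusion with the six-membered ring B, because that ring fixes more double-bond character in C5–C6 than in C6–C7 (Mills–Nixon-type bond fixation), while the amine-buffered medium leaves the three trisubstituted alkenes and C2 untouched.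

**Compound list**

1 | geranyl bromide, (E)-1-bromo-3,7-dimethylocta-2,6-diene | CC(C)=CCC/C(C)=C/CBr | starting material
2 | 1-(trimethylsilyl)propyne | CC#C[Si](C)(C)C | starting material
3 | 3-lithio-1-(trimethylsilyl)propyne | [Li]CC#C[Si](C)(C)C | intermediate
4 | (E)-(6,10-dimethylundeca-5,9-dien-1-yn-1-yl)trimethylsilane | CC(C)=CCC/C(C)=C/CCC#C[Si](C)(C)C | intermediate
5 | (E)-6,10-dimethylundeca-5,9-dien-1-yne | CC(C)=CCC/C(C)=C/CCC#C | intermediate
6 | dimethyl[(1E,5E)-2,6,10-trimethylundeca-1,5,9-trien-1-yl]alane | CC(C)=CCC/C(C)=C/CC/C(C)=C/[Al](C)C | intermediate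
7 | (1E,5E)-1-iodo-2,6,10-trimethylundeca-1,5,9-triene | CC(C)=CCC/C(C)=C/CC/C(C)=C/I | intermediate
8 | 2-methylhydroquinone | Cc1cc(O)ccc1O | starting material
9 | 4-[(tert-butyldimethylsilyl)oxy]-2-methylphenol | Cc1cc(O[Si](C)(C)C(C)(C)C)ccc1O | intermediate
10 | 5-[(tert-butyldimethylsilyl)oxy]-2-hydroxy-3-methylbenzaldehyde | O=Cc1cc(O[Si](C)(C)C(C)(C)C)cc(C)c1O | intermediate
11 | (E)-4-{5-[(tert-butyldimethylsilyl)oxy]-2-hydroxy-3-methylphenyl}but-3-en-2-one | CC(=O)/C=C/c1cc(O[Si](C)(C)C(C)(C)C)cc(C)c1O | intermediate
12 | 4-{5-[(tert-butyldimethylsilyl)oxy]-2-hydroxy-3-methylphenyl}butan-2-one | CC(=O)CCc1cc(O[Si](C)(C)C(C)(C)C)cc(C)c1O | intermediate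
13 | 4-[(tert-butyldimethylsilyl)oxy]-2-methyl-6-(3-methylpent-3-en-1-yl)phenol, E/Z mixture | CC=C(C)CCc1cc(O[Si](C)(C)C(C)(C)C)cc(C)c1O | intermediate
14 | (S)-tert-butyl[(2,8-dimethyl-2-vinylchroman-6-yl)oxy]dimethylsilane | C=C[C@]1(C)CCc2cc(O[Si](C)(C)C(C)(C)C)cc(C)c2O1 | intermediate
15 | 9-{2-[(R)-6-((tert-butyldimethylsilyl)oxy)-2,8-dimethylchroman-2-yl]ethyl}-9-borabicyclo[3.3.1]nonane | C1CC2CCCC(C1)B2CC[C@]3(C)CCc4cc(O[Si](C)(C)C(C)(C)C)cc(C)c4O3 | intermediate
16 | (R)-δ-tocotrienol tert-butyldimethylsilyl ether | CC(C)=CCC/C(C)=C/CC/C(C)=C/CC[C@]1(C)CCc2cc(O[Si](C)(C)C(C)(C)C)cc(C)c2O1 | intermediate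
17 | (R)-δ-tocotrienol, (R)-2,8-dimethyl-2-[(3E,7E)-4,8,12-trimethyltrideca-3,7,11-trien-1-yl]chroman-6-ol | CC(C)=CCC/C(C)=C/CC/C(C)=C/CC[C@]1(C)CCc2cc(O)cc(C)c2O1 | intermediate
18 | (R)-6-hydroxy-2,8-dimethyl-2-[(3E,7E)-4,8,12-trimethyltrideca-3,7,11-trien-1-yl]chroman-5-carbaldehyde | CC(C)=CCC/C(C)=C/CC/C(C)=C/CC[C@]1(C)CCc2c(C=O)c(O)cc(C)c2O1 | target

**Step count**

- Total steps: 11.
- Longest linear sequence: 8 steps (steps 4 to 11, from 8 to 18).

**Steps most likely to fail**

**Step 9.**
- Risk: facial discrimination in the oxypalladation may be too weak, because the E and Z isomers of 13 present different alkene faces to the chiral palladium complex. Turnover may also be slow.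
- Fallback: the fallback sets out from 12 and closes ring B by an intramolecular asymmetric Tsuji–Trost allylic etherification instead of an oxidative cyclisation. Horner–Wadsworth–Emmons reaction of 12 with triethyl phosphonoacetate and NaH (excess, the phenol being carried as its salt) gives, after removal of the Z isomer, ethyl (E)-5-{5-[(tert-butyldimethylsilyl)oxy]-2-hydroxy-3-methylphenyl}-3-methylpent-2-enoate F1. Reduction with i-Bu2AlH in CH2Cl2 at −78 °C gives 4-[(tert-butyldimethylsilyl)oxy]-2-[(E)-5-hydroxy-3-methylpent-3-en-1-yl]-6-methylphenol F2. ClCO2Me and pyridine at −20 °C acylate the primary alcohol in preference to the doubly ortho-substituted phenol and give (E)-5-{5-[(tert-butyldimethylsilyl)oxy]-2-hydroxy-3-methylphenyl}-3-methylpent-2-en-1-yl methyl carbonate F3. Pd2(dba)3·CHCl3, N,N'-(cyclohexane-1,2-diyl)bis[2-(diphenylphosphanyl)benzamide] (the enantiomer that leads to 2S) and AcOH in CH2Cl2 then ionise the carbonate, and the phenol attacks the more substituted allyl terminus. The route is rejoined at 14.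

**Step 11.**
- Risk: attack at C7 may compete with attack at C5, and a second formylation may follow, on material that already holds the whole skeleton.
- Fallback: the fallback sets out from 14 and moves the arene functionalisation ahead of the union. Bu4NF cleaves the silyl ether to (S)-2,8-dimethyl-2-vinylchroman-6-ol F4, which is formylated under the conditions of step 11 to (S)-6-hydroxy-2,8-dimethyl-2-vinylchroman-5-carbaldehyde F5. At this C14 stage positional isomers can be separated and the site of the formyl group proven before any coupled material is spent. Excess 9-BBN (3.3 equiv) hydroborates the vinyl group, reduces the aldehyde and borylates the phenol to the tris(9-BBN) adduct F6. Coupling F6 with 7 as in step 10, with hydrolysis of the B–O bonds in the same medium, gives (R)-5-(hydroxymethyl)-δ-tocotrienol F7. MnO2 in CH2Cl2 oxidises the benzylic alcohol, and the route is rejoined at 18.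

**Step 10.**
- Risk: β-hydride elimination or protodeboronation may outrun the coupling if transmetalation from boron is slow, and loss of the silyl group may stay incomplete.
- Fallback: the fallback sets out from 14 and changes the nucleophile to zinc, with a separate deprotection. Hydroboration to 15 followed by NaOH and H2O2 gives (S)-2-{6-[(tert-butyldimethylsilyl)oxy]-2,8-dimethylchroman-2-yl}ethanol F8. An Appel reaction (I2, PPh3, imidazole) gives (S)-tert-butyl{[2-(2-iodoethyl)-2,8-dimethylchroman-6-yl]oxy}dimethylsilane F9. LiCl-assisted insertion of zinc dust in THF gives the alkylzinc iodide F10. Negishi coupling of F10 with 7 under PdCl2(dppf) in THF gives 16, now isolated. Bu4NF in THF then rejoins the route at 17.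

**Further compounds**

F1 | step 9 | ethyl (E)-5-{5-[(tert-butyldimethylsilyl)oxy]-2-hydroxy-3-methylphenyl}-3-methylpent-2-enoate | CCOC(=O)/C=C(\C)CCc1cc(O[Si](C)(C)C(C)(C)C)cc(C)c1O
F2 | step 9 | 4-[(tert-butyldimethylsilyl)oxy]-2-[(E)-5-hydroxy-3-methylpent-3-en-1-yl]-6-methylphenol | OC/C=C(\C)CCc1cc(O[Si](C)(C)C(C)(C)C)cc(C)c1O
F3 | step 9 | (E)-5-{5-[(tert-butyldimethylsilyl)oxy]-2-hydroxy-3-methylphenyl}-3-methylpent-2-en-1-yl methyl carbonate | COC(=O)OC/C=C(\C)CCc1cc(O[Si](C)(C)C(C)(C)C)cc(C)c1O
F4 | step 11 | (S)-2,8-dimethyl-2-vinylchroman-6-ol | C=C[C@]1(C)CCc2cc(O)cc(C)c2O1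
F5 | step 11 | (S)-6-hydroxy-2,8-dimethyl-2-vinylchroman-5-carbaldehyde | C=C[C@]1(C)CCc2c(C=O)c(O)cc(C)c2O1
F6 | step 11 | tris(9-BBN) adduct of F5 (C2'-boryl, benzylic O-boryl, phenolic O-boryl), R at C2 | C1CC2CCCC(C1)B2CC[C@]3(C)CCc4c(COB5C6CCCC5CCC6)c(OB5C6CCCC5CCC6)cc(C)c4O3
F7 | step 11 | (R)-5-(hydroxymethyl)-δ-tocotrienol | CC(C)=CCC/C(C)=C/CC/C(C)=C/CC[C@]1(C)CCc2c(CO)c(O)cc(C)c2O1
F8 | step 10 | (S)-2-{6-[(tert-butyldimethylsilyl)oxy]-2,8-dimethylchroman-2-yl}ethanol | OCC[C@]1(C)CCc2cc(O[Si](C)(C)C(C)(C)C)cc(C)c2O1
F9 | step 10 | (S)-tert-butyl{[2-(2-iodoethyl)-2,8-dimethylchroman-6-yl]oxy}dimethylsilane | ICC[C@]1(C)CCc2cc(O[Si](C)(C)C(C)(C)C)cc(C)c2O1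
F10 | step 10 | (S)-{2-[6-((tert-butyldimethylsilyl)oxy)-2,8-dimethylchroman-2-yl]ethyl}zinc iodide | I[Zn]CC[C@]1(C)CCc2cc(O[Si](C)(C)C(C)(C)C)cc(C)c2O1
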